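97.8 % of the D that reacts turns first into E, because D → E is faster than D → Q, so I choose the next run by what becomes of E.

in all of them: D 0.20 M

| charge | time | remark |
|---|---|---|
| green | 12 h | everything together in a closed stirred flask, run for 12 h |
| ochre |  | one stirred flow tank at steady state, fed with the mixture as stated, mean residence time 60.0 h |
| amber |  | one stirred flow tank at steady state, fed with the mixture as stated, mean residence time 12 h |

    D → E (k1 = 0.48 min⁻¹)
    D → Q (k2 = 0.011 min⁻¹)
    Q → L (k3 = 0.0048 min⁻¹)
    E ⇌ Q (K4 = 2.3, k4 = 0.0016 min⁻¹)

- the stated concentrations are those of everything mixed, before any reaction; amounts are the same in each set-up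
- run time (green): 12 h

- order of the set-ups by the amount of L at the outlet or at the end, in percent of the D put in, highest first (green / ochre / amber)
- amount of L at the outlet or at the end, in percent of the D put in, green
- amount of L at the outlet or at the end, in percent of the D put in, ochre
- amount of L at the outlet or at the end, in percent of the D put in, amber

D has a mean life of 2.04 min, far shorter than the 12 h of green and amber. After those first minutes a portion of the charge stands nearly all in E, the resting state, the form in which it waits. E → Q, with forward constant 0.0016 min⁻¹, is slower than Q → L at 0.0048 min⁻¹, but only by a factor of 3.00, and it runs back, so I name no rate-limiting step and start my reckoning from the amount of E.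

I therefore carry one number, the leak count n: the forward constant of E → Q times the time the mixture stays in the vessel. It is 1.15 for 12 h and 5.76 for ochre's 60.0 h. Setting aside the way back from Q to E and counting all D as reacted, a closed flask keeps e to the power minus n of its E, and a tank keeps one part in one plus n. Whatever is not left in E I send through Q, and the same reckoning with the constant of Q → L gives L:

green, closed, n = 1.15: E left 30.9 %, L about 55.1 %

ochre, tank, n = 5.76: E left 14.5 %, L about 80.9 %

amber, tank, n = 1.15: E left 45.4 %, L about 42.3 %

So if L per D charged is what counts, I charge ochre next. If the time must stay at 12 h, I take the closed flask over the tank, because at the same n the closed flask keeps less E.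

The forecast gives 51.3 % for green, 79.2 % for ochre and 40.1 % for amber, in the order ochre > green > amber, holding that “the tank's back-mixing penalises a sequential chain”, and my figures for the same flasks stand higher than these.

The flask gives 51.4 % for green, 79.2 % for ochre and 40.1 % for amber, in the order ochre > green > amber. With the falling back of Q to E struck out, ochre gives 80.8 %. Put to use on E, n = 5.76 gives 14.5 % in ochre, where the tank holds 16.2 %, and n = 1.15 gives 45.4 % in amber, where the tank holds 48.0 %.

Its constants are those of an exercise.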